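(The data stem from a simulated flask for substances that don't exist; the scatter is artificial.)

Start from the amounts: each flask receives its whole charge of electrophile over the feed, and every percentage counts that whole charge.

in all of them: gas 13 mM (held)
- violet: electrophile 0.33 M (fed, over 20 h); protonated nucleophile 0.264 M; run made earlier
- amber: electrophile 0.44 M (fed, over 20 h); protonated nucleophile 0.264 M; run made earlier
- alpha: electrophile 0.22 M (fed, over 20 h); protonated nucleophile 0.260 M; time 40 h
- gamma: electrophile 0.22 M (fed, over 20 h); protonated nucleophile 0.400 M; time 40 h

- violet (time / h: electrophile / %, target / %): 1.00: 5, 0; 1.50: 9, 0; 2.50: 13, 0; 4.00: 19, 1; 6.00: 28, 2; 10.0: 47, 4; 15.0: 68, 7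
- amber (time / h: electrophile / %, target / %): 0.833: 5, 0; 2.00: 9, 0; 4.00: 19, 0; 6.00: 23, 1; 8.00: 39, 2; 12.0: 56, 4; 15.0: 68, 7

(each reading ± 1.5 percentage points)

- at the start none of free base is dissolved
- steps thought possible: electrophile + nucleophile -> acid set free + target; nucleophile + acid set free <-> protonated nucleophile; acid set free + free base <-> salt of the base; gas <-> free base
- percentages count the whole charge, also what has not yet gone in

1. part of the electrophile that has reacted at the end, alpha
2. part of the electrophile that has reacted at the end, gamma
3. what raising the concentration of protonated nucleophile from its lowest to its highest value here does to the part of the electrophile that has reacted (changes below 5 percentage points count as none) (no change / it falls / it rises)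

Read the last target readings. Violet holds 7% at 15.0 h, and amber, with the larger charge, holds 7% at the same time. So treat the loss of electrophile, as a fraction of the charge, as pseudo-first-order with a constant k'. While little has reacted, the fed fraction grows in step with time. Then k' is 2 times the target reading times the dosing time, divided by the square of the time. Violet's reading gives 0.0124 h⁻¹, and it carries the scatter of 1.5 percentage points.

Now set the times in a row, shortest first. The feed lasts 20 h. A portion fed at a steady rate has stayed, on average, until the asked time minus half the dosing time, which is 30.0 h. The life of the electrophile, one over k', is 80.4 h, longer than both. So I expect alpha at the end of the feed to be still mostly electrophile.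

Count the turnovers, the turnover count being k' times the mean stay: 0.373. Less than one turnover leaves 68.9%, so my figure for alpha is 31.1% reacted. Both runs used 0.264 M of protonated nucleophile, so they say nothing about gamma; the count reaches gamma only if k' stays as it is.

The forecast gives 27% for alpha (20% to 33%), below my figure, and 33% for gamma (25% to 41%), with the verdict it rises: “The rise is modest, near the threshold, but it is a rise.”

The flask gives 32.9% for alpha and 33.2% for gamma, a difference of 0.27 points: no change.

    electrophile + nucleophile → acid set free + target (k = 0.0151 M⁻¹ min⁻¹)
    nucleophile + acid set free ⇌ protonated nucleophile, settled at all times (K = 9100 M⁻¹)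
    acid set free + free base ⇌ salt of the base, settled at all times (K = 2.69 × 10⁶ M⁻¹)
    gas ⇌ free base, rate k4*(csat - [free base]) (kL = 0.00506 min⁻¹)

Count alpha again: 67% left at 40.0 h is 0.400 turnovers, against the 0.373 counted. By the first step, k' is its rate constant times the nucleophile, so carry the count to the neighbour of gamma with 0.37 M of electrophile. There the nucleophile stands at 0.00724 M at 40.0 h, about half of gamma's 0.0140 M. The count falls to 0.193, which leaves 82.5%. The neighbour holds 79%.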